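You read this flask once, at 3.0 h; here is what it holds and what you are asked.

    gas phase ⇌ dissolved gas, rate k1*(csat - [dissolved gas]) (k1 = 0.78 /s, csat = 120 mM)
    substrate + dissolved gas + catalyst → catalyst + target (k2 = 5800 /M²/s)
    substrate + target → side product (k3 = 0.22 /M/s)

substrate 0.25 M; gas phase 120 mM (held); catalyst 0.87 mol%; time 3.0 h

- in percentages every species weighs as the substrate in it: one side product counts as two
- at the start none of the gas is dissolved
- the reaction counts as stopped when no species that holds the substrate changes by six tenths of a point or more over the second half of the time
- run time (flask): 3.0 h

- at 3.0 h, what has stopped the reaction, if anything has (all of the substrate has reacted / it is still moving / no working catalyst is left)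
- amount of target at 3.0 h, in percent of the substrate charged
- amount of side product at 3.0 h, in percent of the substrate charged

My reckoning takes a as the fraction of the charge still substrate and p as the fraction that is target.

1. The curve starts flat: dissolved gas begins at zero and fills with a time constant of 1.28 s.

2. Then a falls down a steep slope that eases gently. Gas crosses at most at 0.374 /s in fractions of the charge. The catalyst's pull on dissolved gas at full charge is m = 4.04 times the transfer coefficient, so near the start transfer is the rate-limiting step, and as m·a comes down to 1 the two steps are of like size.

3. The knee lies at a = 0.248, after 2.93 s. Below it the decay tends to pseudo-first-order, with a half-life nearing 0.458 s, so the curve flattens onto zero long before the reading.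

4. Both steps use substrate in proportion to a, so side step over target step is s·p·(1 + m·a), with s = 0.0363. Take the even case, ratio 1, as the zero of the scale. With p close to 1 − a, the ratio peaks at a = 0.376 and reaches 0.0571, which is less than even.

5. Summed over the fall of a and counted double, this gives s(1 + m/3) = 8.53%, the leak: the fraction of the charge that ends as side product. Target levels off at 91.5%.

The forecast says all of the substrate has reacted, with target 92.2% and side product 7.8%: “The side reaction only runs during those few seconds while substrate and target coexist”. My side product is higher than its figure by 0.73 percentage points.

The simulation gives all of the substrate has reacted, with target 91.3% and side product 8.70%.

In this flask the leak stands 0.17 points below the simulated side product. For the neighbour charged with 0.42 M of substrate, loading held, the leak gives 17.5%, and that flask ends at 15.2%, so there the leak runs high. This flask has come to rest: substrate is 0% at 0.300 h. Target is 91.3% at 30.0 h, and ten times the time changes side product by 0 points.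

The numbers are invented; no experiment stands behind them.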